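All runs stem from a simulated flask from invented constants; scatter was added.

At early times the earlier runs look alike: at 0.208 d intermediate A reads 68 % with 0.10 M of substrate and 68 % with 0.40 M. We want the best time for a flask between them.

| flask | substrate | partner | capture agent | protic impurity | remark | time |
|---|---|---|---|---|---|---|
| north-east | 0.10 M | 0.50 M | 0.020 M | 0.060 M | run made earlier |  |
| south-east | 0.40 M | 0.50 M | 0.020 M | 0.060 M | run made earlier |  |
| south | 0.20 M | 0.50 M | 0.040 M | 0.060 M | run made earlier |  |
| flask | 0.20 M | 0.500 M | 0.0200 M | 0.0600 M |  | 15 d |

- north-east (time / d: intermediate A / %, target / %): 0.0833: 60, 9; 0.208: 68, 8; 0.417: 64, 4; 0.833: 56, 6; 2.08: 40, 4; 4.00: 31, 3; 10.0: 24, 3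
- south-east (time / d: intermediate A / %, target / %): 0.0833: 57, 10; 0.208: 68, 5; 0.417: 66, 3; 0.833: 62, 5; 2.08: 48, 1; 4.00: 41, 0; 10.0: 27, 3
- south (time / d: intermediate A / %, target / %): 0.0833: 58, 9; 0.250: 66, 7; 0.833: 52, 0; 3.00: 33, 0; 10.0: 24, 5

(scatter of a reading: 1.5 percentage points)

- the best time, 15 d at the latest, for intermediate A
- the amount of intermediate A, in percent of the substrate charged, at that time



Two numbers in the south-east run seem not to fit. Its capture agent is 5.00 % of the substrate, yet intermediate A falls by 41 percentage points by 10.0 d, more than that charge accounts for. So we reckon with the fraction left. Suppose each capture agent removes one substrate equivalent for good, and intermediate A settles at a fixed part of the rest, the other part going mostly to forms we do not read; then the fall asks for no more capture agent than was charged. The fraction left is the charged substrate less the capture agent, over the charged substrate, and the last reading divided by it gives 30.0 %, 28.4 % and 30.0 % in the three runs. Their mean is the late share 29.5 %. The flask has a fraction left of 90.0 %, so we expect 26.5 % late, below the early readings, and we look for the best time early.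

The forecast gives 0.23 d (range 0.16 d to 0.32 d) and 68 % (range 66 % to 70 %), holding that “Nothing suggests a late rebound, so the best time should be the early maximum”.

The flask gives 67.3 % at 0.232 d, inside both ranges. It already holds 63.2 % at 0.116 d, so the peak is broad.

    substrate + partner ⇌ target (K = 0.740 M⁻¹, k = 0.250 M⁻¹ h⁻¹)
    capture agent + intermediate A → trapped intermediate (k = 0.670 M⁻¹ h⁻¹)
    substrate ⇌ intermediate A (K = 7.00, k = 0.650 h⁻¹)
    partner + protic impurity → quenched reagent (k = 0.250 M⁻¹ h⁻¹)
    substrate ⇌ intermediate B (K = 18.0, k = 0.0880 h⁻¹)

At 15 d the flask holds 24.2 % of intermediate A, against our 26.5 %. The neighbour flask, charged with 0.080 M of capture agent, has a fraction left of 60.0 %, so the late share gives 17.7 %. The neighbour flask ends at 16.1 %, with 40.0 % trapped intermediate and 0 % of its capture agent, the limiting reagent of the trapping, remaining. Both reckonings stand higher than the simulated amounts, but the ratio of the two flasks, 0.665, matches the ratio of their fractions left, 0.667. The highest amount of intermediate A in the neighbour flask is 60.4 %.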